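## The problem

Target 17 is a meso cyclobutane. C1 and C2 are adjacent quaternary carbons, each bearing a methyl group and a 4-methoxy-3-methyl-2-oxo-2H-pyran-6-yl ring attached through C6′; C3 and C4 each bear a carboxylic acid. The stereodescriptors place the two acids cis to each other and to both methyl groups, with both pyranones on the opposite face. A mirror plane through the midpoints of C1–C2 and C3–C4 makes the halves equivalent, so the synthesis can run in two directions at once and needs no absolute control.

Three relations must be set: C1/C2 cis, C3/C4 cis, and the C1/C2 pair against the C3/C4 pair. The quaternary centres cannot epimerise once made and therefore fix a face; C3 and C4 are α to carboxyl groups and can be lost to base. The C1–C2 bond between two quaternary carbons is the hardest to form intermolecularly.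

Sensitive groups: the pyranones are vinylogous carbonates that open with hydroxide; their 5,6-dihydro precursors open through C5′ deprotonation; a cis-1,2-diacid closes to its anhydride when activated.

The enabling feature is that each heterocycle (O1′, C2′=O, C3′–CH3, C4′–OCH3, C5′–H, C6′) hangs from a quaternary ring carbon through C6′. A formyl group there cannot enolise, is the smallest electrophile available at a neopentyl site, and already carries the oxygen that becomes O1′.

## Retrosynthesis

**17 ⇒ 16.** Only the two ester C–O bonds are cut. tert-Butyl esters are chosen over methyl esters because acidolysis spares the pyranones and the C3/C4 centres, whereas hydroxide or nucleophilic demethylation would threaten both. The forward step must be a clean acidolysis.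

**16 ⇒ 14.** The C5′=C6′ double bonds are saturated in the retrosynthetic sense, turning each C6′ into a carbinol carbon. The neighbouring option, building the pyranone directly by acylation at an acyl group on C1/C2, would ask a hindered neopentyl acyl derivative to react twice. The forward reaction must dehydrogenate without base, because dihydropyranones ring-open once C5′ is deprotonated.

**14 ⇒ 9 + two molecules of 11.** In each ring the C5′–C6′ and O1′–C2′ bonds are cut. Cutting C1–C6′ instead would require substitution at a quaternary carbon; cutting inside the C2′–C5′ unit would leave longer, enolisable chains on the ring. The precursor pair is much simpler: the symmetric dialdehyde 9 and the C7 ester 11, which already holds the 3′-methyl and 4′-methoxy groups. The forward step must add through the γ-carbon twice, lactonise, and leave C3/C4 untouched.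

**9 ⇒ 8.** The two formyl carbons are reconnected as a CH=CH bridge (retro-ozonolysis). A ring guarantees that the formyl groups are cis. Deriving them from a second pair of carboxyl groups would instead require differentiating four carboxyl carbons.

**8 ⇒ 6 (through 7).** The ester C–O bonds are cut back to the cyclic anhydride 6, the form needed in the photochemical step.

**6 ⇒ 5.** The bond between the two methyl-bearing bridgeheads (C1–C2 of the target) is cut, giving the cyclohexadiene 5. A 4π ring closure makes the vicinal quaternary centres intramolecularly, which an intermolecular cycloaddition to a tetrasubstituted alkene would do less readily. The forward closure must place the anhydride anti to the new CH=CH bridge.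

**5 ⇒ 4 ⇒ 1 + 2 (through 3).** The sulfinyl bridge is put back and the C1–C4 and C2–C3 bonds are cut in a Diels–Alder sense. The S-oxide 3 is preferred to the corresponding sulfone because its adduct 4 is stable at low temperature. The diene 5 is therefore unveiled only after 2 has been removed, and cannot add a second molecule of 2. Compounds 1 and 2 are commercial; the cis relation of C3/C4 comes from 2.

**11 ⇒ 10.** The enol ether C–O bond is cut back to the commercial β-keto ester 10.

## Roads not taken

**Alternative 1:** The cut is the C1–C4 and C2–C3 pair of the cyclobutane. Forward, triplet-sensitised irradiation of 2,3-dimethylmaleic anhydride A1 with excess maleic anhydride 2 would give the cis-anti-cis dianhydride A2.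
- Merits: one step from two commodity anhydrides builds the ring, both quaternary centres and all four stereocentres. The anti arrangement is sterically enforced, and C3/C4 arrive at the acid oxidation level.
- Weak points: A1 and 2 each homodimerise. More seriously, the anhydride that must be transformed sits on the quaternary carbons and is the hindered one, while the anhydride to be kept is the exposed one, so reactivity runs the wrong way. Each pyranone would then have to grow from a neopentyl acyl group by C-acylation of a dienolate, twice on adjacent carbons.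
- Comparison: this road is better in step count to the carbocycle and in certainty of relative configuration. The chosen plan has to set against that an uncertain facial course in step 3. In return it delivers aldehydes at the hindered sites and esters at the others, already differentiated.

**Alternative 2:** The cut is the C4–carboxyl bond. Forward, Pd(OAc)2 with AgOAc under carbon monoxide would cleave the C4–H bond cis to the 8-aminoquinoline amide of the mono-amide A3, insert CO and close the N-quinolyl imide A4.
- Merits: the palladacycle geometry guarantees the cis relation of C3 and C4, as securely as the use of 2 does in the chosen plan. One carboxyl fewer is carried through the sequence.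
- Weak points: A3 lacks the mirror plane, so two-directional work ends early, and A3 is no easier to make than 16. The reaction is a methylene C–H carbonylation beside a quaternary carbon. The electron-rich pyranone C5′–H bonds are exposed to divalent palladium and the silver oxidant. Freeing the diacid from A4 needs imide and quinolyl-amide cleavage under conditions that the pyranones and the C3/C4 centres are unlikely to survive.
- Comparison: weaker overall; its one real asset, the guaranteed cis-diacid, is matched by the chosen plan.

**Alternative 3:** The cut is C1–C6′ and C2–C6′. Forward, 3,6-dimethyl-1,2,4,5-tetrazine A6 would add across the ring double bond of dimethyl cis-3,4-dimethylcyclobut-3-ene-1,2-dicarboxylate A5 and lose N2, giving the dihydropyridazine A7.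
- Merits: the reaction is thermal and attacks the cyclobutene face anti to the esters. That settles exactly the relation that is least certain in the chosen plan. A5 is two steps from 2.
- Weak points: A6 is among the least reactive tetrazines and must add to a tetrasubstituted alkene while forming two adjacent quaternary centres. The cyclic azine of A7 then has to be hydrolysed against its own stability to the diketone A8. A8 is a 1,4-diketone that can close to a cyclopentenone under the enolising conditions needed next. Each methyl ketone still needs acylation, cyclisation and O-methylation beside epimerisable esters.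
- Comparison: better in facial certainty. The chosen plan sets against it a non-enolisable dialdehyde that accepts the whole C2′–C5′ unit in one operation.

Key step: step 7

Remark on the chemistry: the target is meso, so only relative configuration matters; tert-butyl esters replace methyl esters as spectators so that the last step is an acidolysis.

## Route

Step 1
Reactants: 1 2,5-dimethylthiophene; 2 maleic anhydride
Product: 4 endo-1,4-dimethyl-7-thiabicyclo[2.2.1]hept-5-ene-2,3-dicarboxylic anhydride 7-oxide (sulfinyl oxygen toward the C2–C3 bridge), via 2,5-dimethylthiophene 1-oxide 3 (not isolated)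
Conditions: mCPBA, BF3·OEt2, CH2Cl2, −20 °C
Reagents that add atoms: mCPBA (3-chloroperoxybenzoic acid), OOC(=O)c1cccc(Cl)c1
Why: Oxidative cycloaddition: the BF3-complexed S-oxide 3 is a non-aromatic diene that 2 traps in a Diels–Alder reaction at low temperature before further oxidation. Addition is suprafacial, so the anhydride stays cis (the C3/C4 relation of the target); the expected endo sense and the sulfur configuration are both erased in step 2.

Step 2
Reactants: 4 endo-1,4-dimethyl-7-thiabicyclo[2.2.1]hept-5-ene-2,3-dicarboxylic anhydride 7-oxide
Product: 5 cis-3,6-dimethylcyclohexa-3,5-diene-1,2-dicarboxylic anhydride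
Conditions: PhMe, 110 °C, Ar
Reagents that add atoms: none
Why: Retro-cheletropic extrusion of sulfur monoxide from the 7-thianorbornene S-oxide unveils the 1,3-diene when no dienophile is left, so a second Diels–Alder addition cannot follow. The cis ring fusion is untouched; exclusion of air and the lowest effective temperature guard the dihydro oxidation level.

Step 3
Reactants: 5 cis-3,6-dimethylcyclohexa-3,5-diene-1,2-dicarboxylic anhydride
Product: 6 exo-1,4-dimethylbicyclo[2.2.0]hex-5-ene-2,3-dicarboxylic anhydride (anhydride cis to the bridgehead methyl groups and anti to the CH=CH bridge)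
Conditions: hν (254 nm), Et2O, 0 °C
Reagents that add atoms: none
Why: Photochemical disrotatory 4π electrocyclisation joins the two methyl-bearing diene termini, creating the vicinal quaternary centres, necessarily cis. The fused anhydride suppresses the competing conrotatory ring opening, which would put a trans double bond into a nine-membered ring. The anhydride is expected to swing to the convex face, away from the developing cyclobutene (the less congested cis-anti-cis tricycle); the product is kept below 40 °C to avoid thermal reversion.

Step 4
Reactants: 6 exo-1,4-dimethylbicyclo[2.2.0]hex-5-ene-2,3-dicarboxylic anhydride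
Product: 8 di-tert-butyl exo,cis-1,4-dimethylbicyclo[2.2.0]hex-5-ene-2,3-dicarboxylate, via diacid 7 (not isolated)
Conditions: H2O, THF, 40 °C; evaporation; O-tert-butyl-N,N′-diisopropylisourea, CH2Cl2, 25 °C
Reagents that add atoms: water, O; O-tert-butyl-N,N′-diisopropylisourea, CC(C)NC(=NC(C)C)OC(C)(C)C
Why: Anhydride hydrolysis, then O-alkylation of both acids by the isourea (proton transfer followed by tert-butyl transfer). This neutral esterification does not activate the acyl groups, so the anhydride cannot re-form, and it touches neither the α-stereocentres nor the strained alkene.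

Step 5
Reactants: 8 di-tert-butyl exo,cis-1,4-dimethylbicyclo[2.2.0]hex-5-ene-2,3-dicarboxylate
Product: 9 di-tert-butyl 3,4-diformyl-3,4-dimethylcyclobutane-1,2-dicarboxylate (meso; esters cis to each other and to both methyl groups; formyl groups on the opposite face)
Conditions: O3, CH2Cl2, −78 °C; PPh3, −78 °C → 25 °C
Reagents that add atoms: ozone, [O-][O+]=O
Why: Ozonolysis of the cyclobutene with reductive work-up cleaves the CH=CH bridge into two formyl groups, which stay cis to each other and trans to the esters. No alcohol is used, so the cis-1,4-dialdehyde is not trapped as a cyclic acetal.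

Step 6
Reactants: 10 methyl 2-methylacetoacetate
Product: 11 methyl (E)-3-methoxy-2-methylbut-2-enoate
Conditions: HC(OMe)3, H2SO4 (cat.), MeOH, 25 °C; distillation
Reagents that add atoms: trimethyl orthoformate, COC(OC)OC
Why: Acid-catalysed ketalisation by the orthoformate, then loss of methanol to the conjugated enol ether. The E isomer (C4 methyl cis to the ester) is expected to predominate, and either isomer leads to the same dienolate.

Step 7
Reactants: 9 di-tert-butyl 3,4-diformyl-3,4-dimethylcyclobutane-1,2-dicarboxylate; 11 methyl (E)-3-methoxy-2-methylbut-2-enoate (two molecules)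
Product: 14 di-tert-butyl 3,4-bis(4-methoxy-3-methyl-2-oxo-5,6-dihydro-2H-pyran-6-yl)-3,4-dimethylcyclobutane-1,2-dicarboxylate (ring configuration as in 9; C6′ epimers), via lithium dienolate 12 (not isolated), via dilithium bis-alkoxide 13 (not isolated)
Conditions: i-Pr2NH, n-BuLi, THF, −78 °C; 11; then 9, −78 → 0 °C; AcOH
Reagents that add atoms: none
Why: Lithium diisopropylamide removes a proton from the C4 methyl group of 11, which the E geometry holds next to the ester carbonyl, giving the extended enolate 12. Its γ-carbon, the only unhindered nucleophilic terminus because the α-carbon is fully substituted, adds to each non-enolisable formyl group of 9, forming the two C5′–C6′ bonds and the dialkoxide 13. On warming, each alkoxide attacks the methyl ester held cis across the C2=C3 bond in a 6-exo-trig acyl substitution, expelling methoxide, forming the two O1′–C2′ bonds and closing both 5,6-dihydropyran-2-one rings. The closest known reaction type is the vinylogous aldol addition–lactonisation of lithium dienolates of 3-methoxybut-2-enoates with aldehydes to give 6-substituted 4-methoxy-5,6-dihydropyran-2-ones. The two new C6′ stereocentres form without control and need none, since both become sp2 in step 8. The step needs γ- over α-attack (secured by the α-methyl and β-methoxy groups), aldehyde over ester attack (tert-butyl esters beside quaternary carbons are shielded) and no proton loss from C3/C4 (−78 °C, addition of 9 to excess 12). Lactonisation onto a ring ester cannot compete, because each carbinol carbon is trans to the neighbouring ester and a trans-fused γ-lactone on a cyclobutane is prohibitively strained.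

Step 8
Reactants: 14 di-tert-butyl 3,4-bis(4-methoxy-3-methyl-2-oxo-5,6-dihydro-2H-pyran-6-yl)-3,4-dimethylcyclobutane-1,2-dicarboxylate
Product: 16 di-tert-butyl 3,4-bis(4-methoxy-3-methyl-2-oxo-2H-pyran-6-yl)-3,4-dimethylcyclobutane-1,2-dicarboxylate (ring configuration as in 9), via bis(5′-bromo) lactone 15 (not isolated)
Conditions: NBS, AIBN (cat.), PhCF3, 80 °C; then Et3N, CH2Cl2, 25 °C
Reagents that add atoms: none
Why: Wohl–Ziegler bromination at C5′, the methylene allylic to the C3′=C4′ enol ether bond, followed by E2 loss of HBr across C5′–C6′. This is the classical base-mild conversion of 6-alkyl-5,6-dihydropyran-2-ones into pyran-2-ones. Any bromide formed at C3′ by an ionic path is the allylic isomer and should lose HBr in a 1,4-sense to the same pyranone.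

Step 9
Reactants: 16 di-tert-butyl 3,4-bis(4-methoxy-3-methyl-2-oxo-2H-pyran-6-yl)-3,4-dimethylcyclobutane-1,2-dicarboxylate
Product: 17 3,4-bis(4-methoxy-3-methyl-2-oxo-2H-pyran-6-yl)-3,4-dimethylcyclobutane-1,2-dicarboxylic acid (meso; acids cis to each other and to both methyl groups; pyranones on the opposite face)
Conditions: CF3CO2H, CH2Cl2, 25 °C
Reagents that add atoms: none
Why: Acidolysis of the tert-butyl esters with loss of 2-methylpropene. No base or nucleophile is present, so the pyranones and the C3/C4 centres are unaffected and the diacid is not dehydrated.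

## Compound list

1 | 2,5-dimethylthiophene | Cc1ccc(C)s1 | starting material
2 | maleic anhydride | O=C1C=CC(=O)O1 | starting material
3 | 2,5-dimethylthiophene 1-oxide (BF3-complexed, formed in the flask) | CC1=CC=C(C)S1=O | intermediate
4 | endo-1,4-dimethyl-7-thiabicyclo[2.2.1]hept-5-ene-2,3-dicarboxylic anhydride 7-oxide (sulfinyl oxygen toward the anhydride-bearing bridge) | C[C@@]12C=C[C@@](C)([S@@]1=O)[C@@H]1C(=O)OC(=O)[C@H]21 | intermediate
5 | cis-3,6-dimethylcyclohexa-3,5-diene-1,2-dicarboxylic anhydride | CC1=CC=C(C)[C@@H]2C(=O)OC(=O)[C@H]12 | intermediate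
6 | exo-1,4-dimethylbicyclo[2.2.0]hex-5-ene-2,3-dicarboxylic anhydride (anhydride cis to the methyl groups, anti to CH=CH) | C1=C[C@@]2(C)[C@@H]3C(=O)OC(=O)[C@@H]3[C@]21C | intermediate
7 | exo,cis-1,4-dimethylbicyclo[2.2.0]hex-5-ene-2,3-dicarboxylic acid | C1=C[C@@]2(C)[C@H](C(=O)O)[C@H](C(=O)O)[C@]21C | intermediate
8 | di-tert-butyl exo,cis-1,4-dimethylbicyclo[2.2.0]hex-5-ene-2,3-dicarboxylate | C1=C[C@@]2(C)[C@H](C(=O)OC(C)(C)C)[C@H](C(=O)OC(C)(C)C)[C@]21C | intermediate
9 | di-tert-butyl 3,4-diformyl-3,4-dimethylcyclobutane-1,2-dicarboxylate (meso; formyls cis, trans to the esters) | O=C[C@@]1(C)[C@H](C(=O)OC(C)(C)C)[C@H](C(=O)OC(C)(C)C)[C@@]1(C)C=O | intermediate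
10 | methyl 2-methylacetoacetate | COC(=O)C(C)C(C)=O | starting material
11 | methyl (E)-3-methoxy-2-methylbut-2-enoate | C/C(OC)=C(/C)C(=O)OC | intermediate
12 | lithium 1,3-dimethoxy-2-methylbuta-1,3-dien-1-olate | C=C(OC)C(C)=C([O-])OC.[Li+] | intermediate
13 | dilithium bis-alkoxide of the bis(γ-adduct): di-tert-butyl 3,4-bis[(E)-1-oxido-3,5-dimethoxy-4-methyl-5-oxopent-3-en-1-yl]-3,4-dimethylcyclobutane-1,2-dicarboxylate (carbinol epimers) | COC(=O)/C(C)=C(OC)\CC([O-])[C@@]1(C)[C@H](C(=O)OC(C)(C)C)[C@H](C(=O)OC(C)(C)C)[C@@]1(C)C([O-])C/C(OC)=C(C)\C(=O)OC.[Li+].[Li+] | intermediate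
14 | di-tert-butyl 3,4-bis(4-methoxy-3-methyl-2-oxo-5,6-dihydro-2H-pyran-6-yl)-3,4-dimethylcyclobutane-1,2-dicarboxylate (C6′ epimers) | COC1=C(C)C(=O)OC(C1)[C@@]2(C)[C@H](C(=O)OC(C)(C)C)[C@H](C(=O)OC(C)(C)C)[C@@]2(C)C1CC(OC)=C(C)C(=O)O1 | intermediate
15 | di-tert-butyl 3,4-bis(5-bromo-4-methoxy-3-methyl-2-oxo-5,6-dihydro-2H-pyran-6-yl)-3,4-dimethylcyclobutane-1,2-dicarboxylate (bromide epimers) | COC1=C(C)C(=O)OC(C1Br)[C@@]2(C)[C@H](C(=O)OC(C)(C)C)[C@H](C(=O)OC(C)(C)C)[C@@]2(C)C1OC(=O)C(C)=C(OC)C1Br | intermediate
16 | di-tert-butyl 3,4-bis(4-methoxy-3-methyl-2-oxo-2H-pyran-6-yl)-3,4-dimethylcyclobutane-1,2-dicarboxylate | COc1cc([C@@]2(C)[C@H](C(=O)OC(C)(C)C)[C@H](C(=O)OC(C)(C)C)[C@@]2(C)c2cc(OC)c(C)c(=O)o2)oc(=O)c1C | intermediate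
17 | 3,4-bis(4-methoxy-3-methyl-2-oxo-2H-pyran-6-yl)-3,4-dimethylcyclobutane-1,2-dicarboxylic acid (meso) | COc1cc([C@@]2(C)[C@H](C(=O)O)[C@H](C(=O)O)[C@@]2(C)c2cc(OC)c(C)c(=O)o2)oc(=O)c1C | target

## Step count and least certain steps

Total: 9 steps. Longest linear sequence: 8 steps (steps 1–5 and 7–9); step 6 is a one-step side branch.

**Step 7 (key step).** After the first addition, the new alkoxide can add to the neighbouring cis-formyl group. The resulting cyclic hemiacetal alkoxide would stall the second addition or pass on hydride. Proton transfer from C3/C4 would cause epimerisation. Excess base on warming could deprotonate C5′ and open a finished lactone.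

The fallback moves the same bond formations to Lewis-acidic conditions. It sets out from 9 and 11. Compound 11 is silylated (lithium diisopropylamide, then Me3SiCl, THF, −78 °C) to [(1,3-dimethoxy-2-methylbuta-1,3-dien-1-yl)oxy]trimethylsilane F1. F1 adds to 9 in a vinylogous Mukaiyama aldol reaction (BF3·OEt2, CH2Cl2, −78 °C) to give the bis(δ-hydroxy-β-methoxy enoate) F2. Acid-catalysed lactonisation of F2 (pyridinium p-toluenesulfonate, PhMe, 60 °C) comes back to the route at 14.

**Step 3.** The disrotatory closure may take the opposite facial course and place the anhydride syn to the CH=CH bridge. That error could not be repaired later, because C1/C2 are quaternary. The bridgehead methyl groups add some strain to the exo pathway, so the steric preference is not assured; photoreversion and aromatisation are lesser risks.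

The fallback fixes the anti relation by cycloaddition to a cyclobutene face and sets out from 2. Triplet-sensitised [2+2] photocycloaddition of 2 with but-2-yne gives 3,4-dimethylcyclobut-3-ene-cis-1,2-dicarboxylic anhydride F3. Hydrolysis and tert-butylation as in step 4 give di-tert-butyl cis-3,4-dimethylcyclobut-3-ene-1,2-dicarboxylate F4. Acetone-sensitised [2+2] photocycloaddition of vinylene carbonate to the face of F4 anti to the esters gives the cyclic carbonate of di-tert-butyl 5,6-dihydroxy-1,4-dimethylbicyclo[2.2.0]hexane-2,3-dicarboxylate F5. Methanolysis (K2CO3, MeOH) gives the cis-diol F6, and glycol cleavage of F6 (NaIO4, THF–H2O) comes back to the route at 9.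

**Step 8.** Hydrogen abstraction may occur at the C3′ methyl groups instead of C5′, or bromination may go too far. HBr formed during the reaction may also strip the tert-butyl esters.

The fallback builds the pyranones at the higher oxidation level and sets out from 9. Addition of the dianion of 10 (NaH, then n-BuLi, THF, 0 → −78 °C) gives the bis(δ-hydroxy-β-keto ester) F7. Dess–Martin oxidation gives the bis(3,5-diketo ester) F8. Enol-lactonisation with DBU (PhMe, 25 °C) gives the bis(4-hydroxy-3-methylpyran-2-one) F9. O-Methylation of F9 (Me2SO4, K2CO3, acetone) comes back to the route at 16.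

**Step 2.** Under thermolysis the liberated sulfur monoxide or traces of air may dehydrogenate the diene to the phthalic anhydride, and the fragments may recombine.

The fallback reaches the same diene by reduction of an arene and sets out from 2. Diels–Alder addition of 2,5-dimethylfuran to 2 gives exo-1,4-dimethyl-7-oxabicyclo[2.2.1]hept-5-ene-2,3-dicarboxylic anhydride F10. Dehydration in cold concentrated H2SO4 gives 3,6-dimethylphthalic anhydride F11. Hydrolysis and reduction with Na/Hg in buffered water give trans-3,6-dimethylcyclohexa-3,5-diene-1,2-dicarboxylic acid F12. Heating F12 with acetic anhydride epimerises one centre and closes the cis anhydride, coming back to the route at 5.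

## Further compounds

F1 | step 7 | [(1,3-dimethoxy-2-methylbuta-1,3-dien-1-yl)oxy]trimethylsilane | C=C(OC)C(C)=C(OC)O[Si](C)(C)C
F2 | step 7 | di-tert-butyl 3,4-bis[(E)-1-hydroxy-3,5-dimethoxy-4-methyl-5-oxopent-3-en-1-yl]-3,4-dimethylcyclobutane-1,2-dicarboxylate (carbinol epimers) | COC(=O)/C(C)=C(OC)\CC(O)[C@@]1(C)[C@H](C(=O)OC(C)(C)C)[C@H](C(=O)OC(C)(C)C)[C@@]1(C)C(O)C/C(OC)=C(C)\C(=O)OC
F3 | step 3 | 3,4-dimethylcyclobut-3-ene-cis-1,2-dicarboxylic anhydride | CC1=C(C)[C@@H]2C(=O)OC(=O)[C@H]12
F4 | step 3 | di-tert-butyl cis-3,4-dimethylcyclobut-3-ene-1,2-dicarboxylate | CC1=C(C)[C@H](C(=O)OC(C)(C)C)[C@@H]1C(=O)OC(C)(C)C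
F5 | step 3 | cyclic carbonate of di-tert-butyl 5,6-dihydroxy-1,4-dimethylbicyclo[2.2.0]hexane-2,3-dicarboxylate (carbonate bridge anti to the esters; configuration at the two carbonate-bearing carbons immaterial) | O=C1OC2C(O1)[C@@]1(C)[C@H](C(=O)OC(C)(C)C)[C@H](C(=O)OC(C)(C)C)[C@]12C
F6 | step 3 | di-tert-butyl 5,6-dihydroxy-1,4-dimethylbicyclo[2.2.0]hexane-2,3-dicarboxylate (cis-diol anti to the esters) | OC1C(O)[C@@]2(C)[C@H](C(=O)OC(C)(C)C)[C@H](C(=O)OC(C)(C)C)[C@]21C
F7 | step 8 | di-tert-butyl 3,4-bis(1-hydroxy-5-methoxy-4-methyl-3,5-dioxopentyl)-3,4-dimethylcyclobutane-1,2-dicarboxylate (epimers) | COC(=O)C(C)C(=O)CC(O)[C@@]1(C)[C@H](C(=O)OC(C)(C)C)[C@H](C(=O)OC(C)(C)C)[C@@]1(C)C(O)CC(=O)C(C)C(=O)OC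
F8 | step 8 | di-tert-butyl 3,4-bis(5-methoxy-4-methyl-3,5-dioxopentanoyl)-3,4-dimethylcyclobutane-1,2-dicarboxylate | COC(=O)C(C)C(=O)CC(=O)[C@@]1(C)[C@H](C(=O)OC(C)(C)C)[C@H](C(=O)OC(C)(C)C)[C@@]1(C)C(=O)CC(=O)C(C)C(=O)OC
F9 | step 8 | di-tert-butyl 3,4-bis(4-hydroxy-3-methyl-2-oxo-2H-pyran-6-yl)-3,4-dimethylcyclobutane-1,2-dicarboxylate | Oc1cc([C@@]2(C)[C@H](C(=O)OC(C)(C)C)[C@H](C(=O)OC(C)(C)C)[C@@]2(C)c2cc(O)c(C)c(=O)o2)oc(=O)c1C
F10 | step 2 | exo-1,4-dimethyl-7-oxabicyclo[2.2.1]hept-5-ene-2,3-dicarboxylic anhydride | C[C@@]12C=C[C@@](C)(O1)[C@H]1C(=O)OC(=O)[C@@H]21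
F11 | step 2 | 3,6-dimethylphthalic anhydride | Cc1ccc(C)c2C(=O)OC(=O)c12
F12 | step 2 | trans-3,6-dimethylcyclohexa-3,5-diene-1,2-dicarboxylic acid (racemic) | CC1=CC=C(C)[C@H](C(=O)O)[C@H]1C(=O)O
A1 | alternative 1 | 2,3-dimethylmaleic anhydride | CC1=C(C)C(=O)OC1=O
A2 | alternative 1 | cis-anti-cis 1,2-dimethylcyclobutane-1,2,3,4-tetracarboxylic 1,2:3,4-dianhydride | O=C1OC(=O)[C@@]2(C)[C@H](C(=O)O3)[C@H](C3=O)[C@@]12C
A3 | alternative 2 | N-(quinolin-8-yl)-2,3-bis(4-methoxy-3-methyl-2-oxo-2H-pyran-6-yl)-2,3-dimethylcyclobutane-1-carboxamide (amide cis to the methyl groups) | COc1cc([C@@]2(C)[C@H](C(=O)Nc3cccc4cccnc34)C[C@@]2(C)c2cc(OC)c(C)c(=O)o2)oc(=O)c1C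
A4 | alternative 2 | N-(quinolin-8-yl) imide of the target diacid | COc1cc([C@@]2(C)[C@H](C(=O)N3c4cccc5cccnc45)[C@H](C3=O)[C@@]2(C)c2cc(OC)c(C)c(=O)o2)oc(=O)c1C
A5 | alternative 3 | dimethyl cis-3,4-dimethylcyclobut-3-ene-1,2-dicarboxylate | CC1=C(C)[C@H](C(=O)OC)[C@@H]1C(=O)OC
A6 | alternative 3 | 3,6-dimethyl-1,2,4,5-tetrazine | Cc1nnc(C)nn1
A7 | alternative 3 | dimethyl 1,2,5,6-tetramethyl-3,4-diazabicyclo[4.2.0]octa-2,4-diene-7,8-dicarboxylate (esters anti to the azine) | CC1=NN=C(C)[C@@]2(C)[C@H](C(=O)OC)[C@H](C(=O)OC)[C@@]12C
A8 | alternative 3 | dimethyl 3,4-diacetyl-3,4-dimethylcyclobutane-1,2-dicarboxylate (acetyls cis, trans to the esters) | CC(=O)[C@@]1(C)[C@H](C(=O)OC)[C@H](C(=O)OC)[C@@]1(C)C(C)=O
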